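If target and other capture product both come from one short-lived species for which the first nucleophile and the second nucleophile compete, that species can be taken at its steady level. The ratio of target to other capture product is then the partition factor (a selectivity factor) times first nucleophile over second nucleophile, and the early share of target follows from the charges.

| flask | solid substrate | first nucleophile | second nucleophile | capture agent | remark | time |
|---|---|---|---|---|---|---|
| east | 2.0 × 10⁻⁴ M | 2.5 equiv | 1.2 equiv | 0.060 mM | the very flask that is asked about, followed so far |  |
| north-west | 2.0 × 10⁻⁴ M | 5 equiv | 1.2 equiv | 0.060 mM | run made earlier |  |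
| flask | 2.0 × 10⁻⁴ M | 2.50 equiv | 1.20 equiv | 0.0600 mM |  | 5.0 min |

east run (percent of the solid substrate charged)

| time / s | target / % | other capture product / % | solid substrate / % |
|---|---|---|---|
| 10.0 | 1.5 | 1.2 | 82.3 |
| 15.0 | 3.8 | 0.5 | 76.0 |
| 40.0 | 6.7 | 4.5 | 43.4 |
| 90.0 | 9.2 | 15.0 | 0 |

north-west run (percent of the solid substrate charged)

| time / min | target / % | other capture product / % | solid substrate / % |
|---|---|---|---|
| 0.833 | 13.9 | 5.0 | 31.6 |
| 2.00 | 4.7 | 10.3 | 1.5 |
| 2.50 | 3.9 | 9.6 | 0 |
| 4.00 | 0.6 | 9.5 | 2.1 |

(each reading ± 1 percentage point)

- share of target in target plus other capture product at 6.0 s
- share of target in target plus other capture product at 5.0 min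
- which of target and other capture product there is more of at 5.0 min

- as a solid, counted per litre of solution: solid substrate
- what was read earlier has a scatter of 1 percentage point, one standard deviation
- at the start none of the solid substrate is in solution

The pooled east readings at 10.0 s and 15.0 s give a factor of 1.50, a reading that carries a scatter of 1 percentage point on each amount and is taken as the upper end of a bracket, not as a strict bound. Later readings are taken as lower ends, since target in the north-west run falls from 13.9% to 0.6%, so a late ratio can stand below the early one. That run at 0.833 min gives 0.667, and the east run at 40.0 s tightens this to 0.715. My own bracket for the east flask at 6.0 s therefore runs from 59.8% to 75.7%.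

The forecast gives 70%, inside this bracket. For 5.0 min it gives 13%, with other capture product ahead, on the ground that “Target is therefore destroyed, not converted, probably by excess first nucleophile”.

The flask gives 70.5% at 6.0 s and 0.101% at 5.0 min, with other capture product ahead at 13.2%.

    starting material → open intermediate (k = 0.0810 s⁻¹)
    first nucleophile + open intermediate → target (k = 9100 L mol⁻¹ s⁻¹)
    second nucleophile + open intermediate → other capture product (k = 7100 L mol⁻¹ s⁻¹)
    open intermediate → solvolysis product (k = 5.20 s⁻¹)
    solid substrate ⇌ starting material, rate k5*(cs5 - [starting material]) while solid is left; crystals form when [starting material] > cs5 (solubility = 0.140 mM, k = 0.0250 s⁻¹)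
    second nucleophile + target → over-reaction product (k = 230 L mol⁻¹ s⁻¹)
    open intermediate + capture agent → trapped intermediate (k = 470 L mol⁻¹ s⁻¹)

The forecast for 5.0 min stands 13 points above the flask, where over-reaction product, made from second nucleophile and target, reaches 38.6% and target stands at 0.0133%. The share at 6.0 s corresponds to a partition factor of 1.15, between the two ends. For the neighbour flask with 6.20 equiv of first nucleophile, the two ends give a share at 6.0 s of 78.7% to 88.5%, and that flask gives 85.6%.

(The numbers in the tables were generated by integration for substances that don't exist, noise included.)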